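**Retrosynthetic overview**
1. The C15–C16 single bond (between the C12–C15 diene and the C16=C17 propenyl-oxazole) is made in the penultimate step by Rh(I)-catalysed syn-hydrodienylation of 2-methyl-4-(prop-1-ynyl)oxazole with the unprotected C1–C15 (E,E)-dienyl MIDA boronate; ester hydrolysis then gives the acid.
2. The feature that allows this: C16 carries only CH3, and C17 is bonded to C4 of the 2-methyloxazole ring, next to ring N3. At the alkyne oxidation level, oxazol-4-yl–C≡C–CH3 is a sterically and electronically differentiated, N-coordinating internal alkyne, so one syn addition forms the bond and the E-trisubstituted C16=C17 alkene together.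
3. C1–C15 fragment: C13–C14 by Heck reaction of a vinyl iodide with vinyl MIDA boronate; C2=C3 and C4=C5 by Wittig reaction and cross-metathesis; C6–C7 by Brown anti-crotylboration; C8–C9 by Brown allylboration; C10–C11 by Evans syn-aldol with (E)-3-iodo-2-methylpropenal.
4. No ring is formed in the route: the only ring, the 2-methyloxazole, is bought as 2-methyloxazole-4-carbaldehyde and homologated to the methyl alkyne (Corey–Fuchs, MeI).
5. Both silyl ethers are removed before the acid-labile trienyl carbinol exists; the Heck reaction, the key step and the saponification run on the free triol.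

Key step: step 17

Remark: chain atoms are numbered C1 (carboxyl carbon) to C17 (the CH on oxazole C4) as in the target; metal alkoxides, aminals and borinates that are only hydrolysed or oxidised during work-up are not numbered.

**Step 1**
Reactants: 1 prop-2-yn-1-ol
Product: 3 (E)-3-iodo-2-methylprop-2-en-1-ol, via alkenylalane 2 (not isolated)
Conditions: Me3Al (3 equiv), Cp2ZrCl2 (0.25 equiv), CH2Cl2, 0 °C → rt; then I2, THF, −30 → 0 °C; aqueous work-up
Reagents that add atoms: trimethylaluminium, C[Al](C)C; iodine, II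
Why: Negishi zirconium-catalysed carboalumination adds CH3 and Al syn across the alkyne (CH3 to the internal carbon), and iodinolysis of the C–Al bond with retention fixes the E geometry of the later C12=C13 unit.

**Step 2**
Reactants: 3 (E)-3-iodo-2-methylprop-2-en-1-ol
Product: 4 (E)-3-iodo-2-methylprop-2-enal
Conditions: activated MnO2 (excess), CH2Cl2, rt; used as a solution
Reagents that add atoms: none
Why: Chemoselective allylic alcohol oxidation on the MnO2 surface, which leaves the vinyl iodide and its geometry untouched.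

**Step 3**
Reactants: 4 (E)-3-iodo-2-methylprop-2-enal; 5 (R)-4-benzyl-3-propanoyloxazolidin-2-one
Product: 7 (R)-4-benzyl-3-[(2R,3R,4E)-3-hydroxy-5-iodo-2,4-dimethylpent-4-enoyl]oxazolidin-2-one, via boron Z-enolate 6 (not isolated)
Conditions: 5, n-Bu2BOTf, Et3N, CH2Cl2, 0 °C; then 4, −78 → 0 °C; pH 7 buffer, MeOH, 30% H2O2, 0 °C
Reagents that add atoms: none
Why: Evans syn-aldol, in which the Z-boron enolate reacts through a closed chair transition state on the face away from the benzyl group and so sets C10 and C11 (2R,3R in the acyl chain) in one step.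

**Step 4**
Reactants: 7 aldol adduct
Product: 8 (2R,3R,4E)-3-hydroxy-5-iodo-N-methoxy-N,2,4-trimethylpent-4-enamide
Conditions: MeNH(OMe)·HCl, Me3Al, CH2Cl2, −20 → 0 °C; Rochelle salt work-up
Reagents that add atoms: N,O-dimethylhydroxylamine hydrochloride, CNOC.Cl
Why: Weinreb transamidation with the aluminium amide, assisted by chelation of the free β-hydroxyl, should release the auxiliary without epimerising C10.

**Step 5**
Reactants: 8 Weinreb amide
Product: 9 (2R,3R,4E)-3-[(tert-butyldimethylsilyl)oxy]-5-iodo-N-methoxy-N,2,4-trimethylpent-4-enamide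
Conditions: TBSOTf, 2,6-lutidine, CH2Cl2, −78 → 0 °C
Reagents that add atoms: tert-butyldimethylsilyl triflate, CC(C)(C)[Si](C)(C)OS(=O)(=O)C(F)(F)F
Why: Silyl ether formation with the reactive triflate, needed for the hindered allylic secondary alcohol; the TBS group also blocks retro-aldol cleavage in the next steps.

**Step 6**
Reactants: 9 silylated Weinreb amide
Product: 10 (2R,3R,4E)-3-[(tert-butyldimethylsilyl)oxy]-5-iodo-2,4-dimethylpent-4-enal
Conditions: DIBAL-H, THF, −78 °C; Rochelle salt work-up; used crude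
Reagents that add atoms: none
Why: DIBAL reduction of a Weinreb amide stops at the aldehyde because the chelated tetrahedral aluminium intermediate survives until work-up, and at −78 °C the α-stereocentre C10 should not epimerise.

**Step 7**
Reactants: 10 aldehyde (C9)
Product: 11 (4S,5S,6R,7E)-6-[(tert-butyldimethylsilyl)oxy]-8-iodo-5,7-dimethylocta-1,7-dien-4-ol
Conditions: (−)-Ipc2B(allyl) (from (+)-α-pinene, salt-free, pentane), Et2O, −78 °C; then 3 M NaOH, 30% H2O2, 0 °C → rt
Reagents that add atoms: (−)-B-allyldiisopinocampheylborane, C=CCB([C@@H]1C[C@@H]2C[C@H]([C@H]1C)C2(C)C)[C@@H]1C[C@@H]2C[C@H]([C@H]1C)C2(C)C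
Why: Brown allylboration through a six-membered chair transition state, in which the (−)-Ipc2B reagent should deliver allyl to the aldehyde face that gives 9S under reagent control, overriding the weak bias of the α-methyl/β-silyloxy aldehyde.

**Step 8**
Reactants: 11 homoallylic alcohol
Product: 12 (4S,5S,6R,7E)-4,6-bis[(tert-butyldimethylsilyl)oxy]-8-iodo-5,7-dimethylocta-1,7-diene
Conditions: TBSOTf, 2,6-lutidine, CH2Cl2, −78 → 0 °C
Reagents that add atoms: tert-butyldimethylsilyl triflate, CC(C)(C)[Si](C)(C)OS(=O)(=O)C(F)(F)F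
Why: Silyl ether formation protects the C9 hydroxyl so that the β-oxy aldehyde of the next step cannot eliminate or form a hemiacetal.

**Step 9**
Reactants: 12 bis-silyl diene
Product: 13 (3S,4S,5R,6E)-3,5-bis[(tert-butyldimethylsilyl)oxy]-7-iodo-4,6-dimethylhept-6-enal
Conditions: OsO4 (2 mol%), NaIO4 (4 equiv), 2,6-lutidine, dioxane/H2O 3:1, rt
Reagents that add atoms: osmium tetroxide (catalytic oxygen carrier), O=[Os](=O)(=O)=O; sodium periodate (terminal oxidant), [Na+].[O-]I(=O)(=O)=O
Why: Johnson–Lemieux oxidative cleavage, in which the terminal monosubstituted alkene should be dihydroxylated far faster than the hindered, iodine-deactivated trisubstituted alkene, with 2,6-lutidine suppressing over-oxidation.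

**Step 10**
Reactants: 13 aldehyde (C7)
Product: 14 (3S,4R,6S,7S,8R,9E)-6,8-bis[(tert-butyldimethylsilyl)oxy]-10-iodo-3,7,9-trimethyldeca-1,9-dien-4-ol
Conditions: trans-2-butene, KOt-Bu, n-BuLi, THF, −78 → −45 °C; (−)-Ipc2BOMe, −78 °C; BF3·OEt2; then 13, −78 °C; 3 M NaOH, 30% H2O2
Reagents that add atoms: trans-2-butene (delivered as the (E)-crotylborane), C/C=C/C
Why: Brown anti-crotylboration, in which the (E)-crotylborane reacts through a chair transition state (C6/C7 anti) and the (−)-Ipc groups select the aldehyde face, so C7 (R) and C6 (S) are set under reagent control.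

**Step 11**
Reactants: 14 terminal alkene
Product: 15 (2E,4S,5R,7S,8S,9R,10E)-7,9-bis[(tert-butyldimethylsilyl)oxy]-5-hydroxy-11-iodo-4,8,10-trimethylundeca-2,10-dienal
Conditions: crotonaldehyde (5 equiv), Hoveyda–Grubbs II (5 mol%), CH2Cl2, 40 °C
Reagents that add atoms: (E)-crotonaldehyde, C/C=C/C=O
Why: Olefin cross-metathesis of the terminal alkene with an enal partner should give the E-enal under thermodynamic control, the trisubstituted vinyl iodide being inert to the ruthenium carbene.

**Step 12**
Reactants: 15 enal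
Product: 16 ethyl (2E,4E,6S,7R,9S,10S,11R,12E)-9,11-bis[(tert-butyldimethylsilyl)oxy]-7-hydroxy-13-iodo-2,6,10,12-tetramethyltrideca-2,4,12-trienoate
Conditions: Ph3P=C(CH3)CO2Et (1.5 equiv), CH2Cl2, rt → 40 °C
Reagents that add atoms: ethyl 2-(triphenylphosphoranylidene)propanoate, CCOC(=O)C(C)=P(c1ccccc1)(c1ccccc1)c1ccccc1
Why: Wittig olefination with a stabilised α-methyl ylide should give the E-trisubstituted enoate and so complete the (2E,4E)-dienoate, the free C7 hydroxyl being tolerated.

**Step 13**
Reactants: 16 bis-silyl dienoate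
Product: 17 ethyl (2E,4E,6S,7R,9S,10S,11R,12E)-7,9,11-trihydroxy-13-iodo-2,6,10,12-tetramethyltrideca-2,4,12-trienoate
Conditions: HF·pyridine, pyridine, THF, 0 °C → rt
Reagents that add atoms: none
Why: Fluoride-driven Si–O cleavage removes both secondary TBS ethers while vinyl iodide and dienoate are untouched; it is done here because the later trienyl carbinol would not tolerate deprotection.

**Step 14**
Reactants: 17 triol vinyl iodide; 18 vinylboronic acid MIDA ester (6-methyl-2-vinyl-1,3,6,2-dioxazaborocane-4,8-dione)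
Product: 19 ethyl (2E,4E,6S,7R,9S,10S,11R,12E,14E)-7,9,11-trihydroxy-2,6,10,12-tetramethyl-15-(6-methyl-4,8-dioxo-1,3,6,2-dioxazaborocan-2-yl)pentadeca-2,4,12,14-tetraenoate
Conditions: 18 (2 equiv), Pd(OAc)2 (10 mol%), P(o-tol)3 (20 mol%), Et3N (3 equiv), anhydrous MeCN, 60 °C
Reagents that add atoms: none
Why: Heck–Mizoroki reaction of an alkenyl iodide with a vinylboronate, in which the sp3-hybridised MIDA boron cannot transmetalate, so carbopalladation at the terminal CH2 and syn β-hydride elimination should give the (E)-C14=C15 dienylboronate with retention at C12=C13.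

**Step 15**
Reactants: 20 2-methyl-1,3-oxazole-4-carbaldehyde
Product: 21 4-(2,2-dibromoethenyl)-2-methyl-1,3-oxazole
Conditions: CBr4, PPh3, Zn dust, CH2Cl2, 0 °C → rt
Reagents that add atoms: carbon tetrabromide, BrC(Br)(Br)Br
Why: Corey–Fuchs dibromo-olefination, a Wittig reaction of Ph3P=CBr2 formed in situ, with zinc keeping the medium neutral for the oxazole.

**Step 16**
Reactants: 21 dibromoalkene
Product: 23 2-methyl-4-(prop-1-yn-1-yl)-1,3-oxazole, via lithium acetylide 22 (not isolated)
Conditions: n-BuLi (2.1 equiv), THF, −78 °C; then MeI, −78 °C → rt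
Reagents that add atoms: iodomethane, CI
Why: Second stage of the Corey–Fuchs sequence, in which Br/Li exchange, α-elimination and 1,2-shift (Fritsch–Buttenberg–Wiechell rearrangement) give the lithium acetylide, which is C-methylated by iodomethane.

**Step 17**
Reactants: 19 dienyl MIDA boronate; 23 2-methyl-4-(prop-1-yn-1-yl)-1,3-oxazole
Product: 25 ethyl (2E,4E,6S,7R,9S,10S,11R,12E,14E,16E)-7,9,11-trihydroxy-2,6,10,12,16-pentamethyl-17-(2-methyl-1,3-oxazol-4-yl)heptadeca-2,4,12,14,16-pentaenoate, via dienylboronic acid 24 (not isolated)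
Conditions: 23 (1.5 equiv), [Rh(cod)OH]2 (2.5 mol%), aq K3PO4 (3 M, 5 equiv), dioxane/H2O 5:1, degassed, 60 °C, dark
Reagents that add atoms: none
Why: The aqueous phosphate hydrolyses the MIDA cage of 19 slowly to the (E,E)-dienylboronic acid 24, which transmetalates to Rh(I)–OH with retention of both olefin geometries; the dienyl–Rh species adds syn across the C16≡C17 triple bond of 23, and water protonates the resulting alkenyl–Rh bond and regenerates Rh–OH. The closest known reaction type is the Rh-catalysed hydroarylation and hydroalkenylation of internal alkynes with aryl- and alkenylboronic acids in aqueous media, including its N-directed version on 2-alkynyl azines. No ring is closed and no stereocentre is formed; the new stereochemical element is the C16=C17 geometry, which should be E because carbon and hydrogen arrive on the same face of the alkyne (syn-carborhodation, then protonolysis with retention), while C12=C13 and C14=C15 are carried through from 19. The step needs regioselectivity (dienyl to C16, H to C17), which three things in the substrate should secure: the methyl-bearing carbon is the less hindered terminus, the alkenyl–Rh bond is placed next to the oxazole where it is conjugated, and N3 beside C4 can pre-coordinate rhodium as the ring nitrogen of a 2-alkynylpyridine does. It also needs chemoselectivity: slow release keeps the fragile dienylboronic acid dilute (less protodeboronation), the α-methyl dienoate is a poor acceptor for Rh-alkenyl conjugate addition compared with the coordinating alkyne used in excess, and the free triol is inert under these aqueous basic conditions.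

**Step 18**
Reactants: 25 ethyl ester
Product: 26 (2E,4E,6S,7R,9S,10S,11R,12E,14E,16E)-7,9,11-trihydroxy-2,6,10,12,16-pentamethyl-17-(2-methyl-1,3-oxazol-4-yl)heptadeca-2,4,12,14,16-pentaenoic acid (CNP0108844.1)
Conditions: LiOH·H2O (10 equiv), THF/MeOH/H2O 2:1:1, 0 °C → rt, dark; then AcOH to pH ~5, EtOAc extraction
Reagents that add atoms: lithium hydroxide, [Li+].[OH-]
Why: Ester saponification (BAc2) with excess hydroxide, with no stereocentre α to a carbonyl and a mild acidification that avoids ionising the C11 trienyl carbinol.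

**Compound list**
1 | prop-2-yn-1-ol | C#CCO | starting material
2 | dimethylaluminium (E)-3-(dimethylalumanyl)-2-methylprop-2-en-1-olate | C[Al](C)/C=C(\C)CO[Al](C)C | intermediate (not isolated)
3 | (E)-3-iodo-2-methylprop-2-en-1-ol | I/C=C(\C)CO | intermediate
4 | (E)-3-iodo-2-methylprop-2-enal | I/C=C(\C)C=O | intermediate
5 | (R)-4-benzyl-3-propanoyloxazolidin-2-one | CCC(=O)N1[C@H](Cc2ccccc2)COC1=O | starting material
6 | (Z)-dibutylboron enolate of 5 | C/C=C(\OB(CCCC)CCCC)N1[C@H](Cc2ccccc2)COC1=O | intermediate (not isolated)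
7 | (R)-4-benzyl-3-[(2R,3R,4E)-3-hydroxy-5-iodo-2,4-dimethylpent-4-enoyl]oxazolidin-2-one | I/C=C(\C)[C@H](O)[C@@H](C)C(=O)N1[C@H](Cc2ccccc2)COC1=O | intermediate
8 | (2R,3R,4E)-3-hydroxy-5-iodo-N-methoxy-N,2,4-trimethylpent-4-enamide | I/C=C(\C)[C@H](O)[C@@H](C)C(=O)N(C)OC | intermediate
9 | (2R,3R,4E)-3-[(tert-butyldimethylsilyl)oxy]-5-iodo-N-methoxy-N,2,4-trimethylpent-4-enamide | I/C=C(\C)[C@H](O[Si](C)(C)C(C)(C)C)[C@@H](C)C(=O)N(C)OC | intermediate
10 | (2R,3R,4E)-3-[(tert-butyldimethylsilyl)oxy]-5-iodo-2,4-dimethylpent-4-enal | I/C=C(\C)[C@H](O[Si](C)(C)C(C)(C)C)[C@@H](C)C=O | intermediate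
11 | (4S,5S,6R,7E)-6-[(tert-butyldimethylsilyl)oxy]-8-iodo-5,7-dimethylocta-1,7-dien-4-ol | I/C=C(\C)[C@H](O[Si](C)(C)C(C)(C)C)[C@@H](C)[C@@H](O)CC=C | intermediate
12 | (4S,5S,6R,7E)-4,6-bis[(tert-butyldimethylsilyl)oxy]-8-iodo-5,7-dimethylocta-1,7-diene | I/C=C(\C)[C@H](O[Si](C)(C)C(C)(C)C)[C@@H](C)[C@@H](O[Si](C)(C)C(C)(C)C)CC=C | intermediate
13 | (3S,4S,5R,6E)-3,5-bis[(tert-butyldimethylsilyl)oxy]-7-iodo-4,6-dimethylhept-6-enal | I/C=C(\C)[C@H](O[Si](C)(C)C(C)(C)C)[C@@H](C)[C@@H](O[Si](C)(C)C(C)(C)C)CC=O | intermediate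
14 | (3S,4R,6S,7S,8R,9E)-6,8-bis[(tert-butyldimethylsilyl)oxy]-10-iodo-3,7,9-trimethyldeca-1,9-dien-4-ol | I/C=C(\C)[C@H](O[Si](C)(C)C(C)(C)C)[C@@H](C)[C@@H](O[Si](C)(C)C(C)(C)C)C[C@@H](O)[C@@H](C)C=C | intermediate
15 | (2E,4S,5R,7S,8S,9R,10E)-7,9-bis[(tert-butyldimethylsilyl)oxy]-5-hydroxy-11-iodo-4,8,10-trimethylundeca-2,10-dienal | I/C=C(\C)[C@H](O[Si](C)(C)C(C)(C)C)[C@@H](C)[C@@H](O[Si](C)(C)C(C)(C)C)C[C@@H](O)[C@@H](C)/C=C/C=O | intermediate
16 | ethyl (2E,4E,6S,7R,9S,10S,11R,12E)-9,11-bis[(tert-butyldimethylsilyl)oxy]-7-hydroxy-13-iodo-2,6,10,12-tetramethyltrideca-2,4,12-trienoate | I/C=C(\C)[C@H](O[Si](C)(C)C(C)(C)C)[C@@H](C)[C@@H](O[Si](C)(C)C(C)(C)C)C[C@@H](O)[C@@H](C)/C=C/C=C(\C)C(=O)OCC | intermediate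
17 | ethyl (2E,4E,6S,7R,9S,10S,11R,12E)-7,9,11-trihydroxy-13-iodo-2,6,10,12-tetramethyltrideca-2,4,12-trienoate | I/C=C(\C)[C@H](O)[C@@H](C)[C@@H](O)C[C@@H](O)[C@@H](C)/C=C/C=C(\C)C(=O)OCC | intermediate
18 | vinylboronic acid MIDA ester | C[N+]12CC(=O)O[B-]1(C=C)OC(=O)C2 | starting material
19 | ethyl (2E,4E,6S,7R,9S,10S,11R,12E,14E)-7,9,11-trihydroxy-2,6,10,12-tetramethyl-15-(6-methyl-4,8-dioxo-1,3,6,2-dioxazaborocan-2-yl)pentadeca-2,4,12,14-tetraenoate | C[N+]12CC(=O)O[B-]1(/C=C/C=C(\C)[C@H](O)[C@@H](C)[C@@H](O)C[C@@H](O)[C@@H](C)/C=C/C=C(\C)C(=O)OCC)OC(=O)C2 | intermediate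
20 | 2-methyl-1,3-oxazole-4-carbaldehyde | Cc1nc(C=O)co1 | starting material
21 | 4-(2,2-dibromoethenyl)-2-methyl-1,3-oxazole | BrC(Br)=Cc1coc(C)n1 | intermediate
22 | lithium (2-methyl-1,3-oxazol-4-yl)acetylide | [Li]C#Cc1coc(C)n1 | intermediate (not isolated)
23 | 2-methyl-4-(prop-1-yn-1-yl)-1,3-oxazole | CC#Cc1coc(C)n1 | intermediate
24 | free (E,E)-dienylboronic acid from 19 (B(OH)2 on C15) | OB(O)/C=C/C=C(\C)[C@H](O)[C@@H](C)[C@@H](O)C[C@@H](O)[C@@H](C)/C=C/C=C(\C)C(=O)OCC | intermediate (not isolated)
25 | ethyl (2E,4E,6S,7R,9S,10S,11R,12E,14E,16E)-7,9,11-trihydroxy-2,6,10,12,16-pentamethyl-17-(2-methyl-1,3-oxazol-4-yl)heptadeca-2,4,12,14,16-pentaenoate | CC(/C=C/C=C(\C)[C@H](O)[C@@H](C)[C@@H](O)C[C@@H](O)[C@@H](C)/C=C/C=C(\C)C(=O)OCC)=C\c1coc(C)n1 | intermediate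
26 | (2E,4E,6S,7R,9S,10S,11R,12E,14E,16E)-7,9,11-trihydroxy-2,6,10,12,16-pentamethyl-17-(2-methyl-1,3-oxazol-4-yl)heptadeca-2,4,12,14,16-pentaenoic acid | CC(/C=C/C=C(\C)[C@H](O)[C@@H](C)[C@@H](O)C[C@@H](O)[C@@H](C)/C=C/C=C(\C)C(=O)O)=C\c1coc(C)n1 | target

**Step count**
Total steps: 18. Longest linear sequence: 16 (steps 1–14, 17 and 18, from prop-2-yn-1-ol).

**Steps most likely to fail**

1. Step 17. What may go wrong: carborhodation with the opposite regiochemistry (dienyl delivered to C17), protodeboronation of the released dienylboronic acid outrunning transmetalation, or conjugate addition of the dienyl–Rh species to the dienoate. The fallback replaces the alkyne hydrodienylation by a cross-coupling of two stereodefined partners. It sets out from 23, which is hydrozirconated with Cp2Zr(H)Cl (THF, rt; excess reagent equilibrates zirconium to the methyl-bearing carbon) and iodinated to (E)-4-(2-iodoprop-1-en-1-yl)-2-methyl-1,3-oxazole F1. Suzuki–Miyaura coupling of F1 with 19 under slow-release conditions (Pd(OAc)2, SPhos, aq K3PO4, dioxane, 60 °C) should form the same C15–C16 bond with retention on both partners and comes back to the route at 25.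

2. Step 14. What may go wrong: carbopalladation with the wrong regiochemistry (a branched 1,1-disubstituted vinylboronate), Pd–H-mediated isomerisation of the new diene, or reduction of the C–I bond when insertion at the hindered alkenylpalladium is slow. The fallback replaces the Heck reaction by a Stille coupling with a bis-metallated C2 linchpin. Commercial (E)-(2-bromoethenyl)boronic acid MIDA ester is stannylated with hexabutylditin (Pd(PPh3)4, toluene, 100 °C) to (E)-[2-(tributylstannyl)ethenyl]boronic acid MIDA ester F2. The fallback sets out from 17, whose Stille coupling with F2 (Pd2(dba)3, AsPh3, DMF, rt → 45 °C) is selective at tin because the MIDA boronate cannot transmetalate, and it comes back to the route at 19.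

3. Step 7. What may go wrong: poor facial selectivity if the α-methyl/β-silyloxy aldehyde and the reagent are mismatched, or partial epimerisation at C10 while the aldehyde is handled. The fallback replaces the reagent-controlled allylation by a substrate-directed reduction. It sets out from 8, which with allylmagnesium bromide (3 equiv, THF, −78 → 0 °C) should give the β-hydroxy ketone (5R,6R,7E)-6-hydroxy-8-iodo-5,7-dimethylocta-1,7-dien-4-one F3. Evans–Saksena reduction (Me4NBH(OAc)3, MeCN/AcOH, −30 °C) delivers hydride intramolecularly from the C11-bound borohydride and should give the 1,3-anti diol (4S,5S,6R,7E)-8-iodo-5,7-dimethylocta-1,7-diene-4,6-diol F4. Bis-silylation (TBSOTf, 2,6-lutidine, CH2Cl2) comes back to the route at 12.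

**Further compounds**
F1 | step 17 | (E)-4-(2-iodoprop-1-en-1-yl)-2-methyl-1,3-oxazole | C/C(I)=C\c1coc(C)n1
F2 | step 14 | (E)-[2-(tributylstannyl)ethenyl]boronic acid MIDA ester | CCCC[Sn](CCCC)(CCCC)/C=C/[B-]12OC(=O)C[N+]1(C)CC(=O)O2
F3 | step 7 | (5R,6R,7E)-6-hydroxy-8-iodo-5,7-dimethylocta-1,7-dien-4-one | I/C=C(\C)[C@H](O)[C@@H](C)C(=O)CC=C
F4 | step 7 | (4S,5S,6R,7E)-8-iodo-5,7-dimethylocta-1,7-diene-4,6-diol | I/C=C(\C)[C@H](O)[C@@H](C)[C@@H](O)CC=C
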